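## Retrosynthetic overview

- The target is opened at two bonds at once, C4–C3 of the chromanone and CH2–aryl of the cyclobutene, which leads back to an achiral 2-(2-arylallyloxy)benzoyl chloride.
- Forward, one Pd(0)/chiral-ligand cycle does both closures: 6-exo acyl–Pd insertion closes the pyranone and sets C3, then the neopentyl Pd activates the only free ortho C–H of the dimethoxyphenyl ring and reductive elimination closes the cyclobutene.
- The benzoyl chloride comes from the benzoic acid and its methyl ester; the aryl allyl ether comes from Mitsunobu coupling of a salicylate with a 2-arylallyl alcohol.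
- The 2-arylallyl alcohol comes from Suzuki coupling of an arylboronic acid with 2-bromoallyl alcohol. Ring order: both benzene rings are bought; pyranone first, cyclobutene second, in the same flask.

Assumption: the target stereocentre is (S). The facial sense of the ligand in step 4 cannot be predicted and must be calibrated; L* (TADDOL-derived N,N-dimethylphosphoramidite, aryl = 3,5-xylyl) is used as the enantiomer that gives the (S)-spirocycle.

## Route

Step 1
Reactants: 1 (2,3-dimethoxyphenyl)boronic acid; 2 2-bromoprop-2-en-1-ol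
Product: 3 2-(2,3-dimethoxyphenyl)prop-2-en-1-ol
Conditions: Pd(PPh3)4 (3 mol %), K2CO3 (2 equiv), DME/H2O 3:1, 80 °C
Reagents that add atoms: none
Why: Suzuki–Miyaura coupling, in which oxidative addition into the vinyl C–Br bond is fast and the free allylic alcohol is tolerated, so no protecting group is needed and no stereocentre is formed.

Step 2
Reactants: 3 2-(2,3-dimethoxyphenyl)prop-2-en-1-ol; 4 methyl 2-hydroxy-4,6-dimethoxybenzoate
Product: 5 methyl 2-{[2-(2,3-dimethoxyphenyl)prop-2-en-1-yl]oxy}-4,6-dimethoxybenzoate
Conditions: PPh3 (1.3 equiv), DIAD (1.3 equiv), THF, 0 °C to rt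
Reagents that add atoms: none
Why: Mitsunobu etherification, in which the salicylate-type phenol is acidic enough to be alkylated by the activated primary allylic alcohol and SN2 and SN2' attack on the symmetrical 2-arylallyl unit give the same ether; no stereocentre is formed.

Step 3
Reactants: 5 methyl 2-{[2-(2,3-dimethoxyphenyl)prop-2-en-1-yl]oxy}-4,6-dimethoxybenzoate
Product: 6 2-{[2-(2,3-dimethoxyphenyl)prop-2-en-1-yl]oxy}-4,6-dimethoxybenzoic acid
Conditions: KOH (5 equiv), MeOH/H2O 4:1, 70 °C; then 1 M HCl to pH 3–4 at 0 °C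
Reagents that add atoms: potassium hydroxide, [K+].[OH-]
Why: Saponification (BAc2 ester hydrolysis), in which hydroxide cleaves the methyl ester while the aryl ethers and the alkene are inert to base, and cold mild acidification avoids protodecarboxylation of the electron-rich acid; no stereocentre is formed.

Step 4
Reactants: 6 2-{[2-(2,3-dimethoxyphenyl)prop-2-en-1-yl]oxy}-4,6-dimethoxybenzoic acid
Product: 10 (S)-4,5,5',7'-tetramethoxyspiro[bicyclo[4.2.0]octa-1,3,5-triene-7,3'-chroman]-4'-one, via acid chloride 7 (not isolated), via alkylpalladium chloride 8 (not isolated), via palladacycle 9 (not isolated)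
Conditions: (i) 1-chloro-N,N,2-trimethylprop-1-en-1-amine (1.1 equiv), toluene, 0 °C to rt, 1 h; (ii) syringe-pump addition (4 h) to Pd(dba)2 (5 mol %), L* (10 mol %; ligand enantiomer chosen for (S)-10), 1-AdCO2H (30 mol %), Cs2CO3 (2 equiv), 4 Å MS, toluene, 100 °C, then 110 °C, 4 h
Reagents that add atoms: none
Why: Proposed new method: an enantioselective Pd(0) domino acylpalladation/C(sp2)–H alkylation, in which Pd(0)L* adds oxidatively to the aroyl chloride, the 1,1-disubstituted alkene inserts 6-exo-trig into the acyl–Pd bond (this closes the pyranone and sets the quaternary C3 centre, the ligand selecting the alkene face), the β-hydrogen-free neopentyl Pd(II) then undergoes carboxylate-assisted concerted metalation–deprotonation at the only free ortho C–H of the 2,3-dimethoxyphenyl ring to give a five-membered C(sp3),C(sp2)-palladacycle, and C–C reductive elimination closes the benzocyclobutene; the closest known reaction types are the Pd(0) domino carbopalladation/C–H activation of 2-arylallyl-tethered aryl halides and carbamoyl chlorides that gives spiro-palladacycles, the Pd(0)-catalysed methyl C(sp3)–H arylation that gives benzocyclobutenes through the same type of palladacycle, and TADDOL-phosphoramidite/Pd(0) C–H functionalisations of carbamoyl chlorides that close four-membered rings enantioselectively.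

## Compound list

1 | (2,3-dimethoxyphenyl)boronic acid | COc1cccc(B(O)O)c1OC | starting material
2 | 2-bromoprop-2-en-1-ol | OCC(Br)=C | starting material
3 | 2-(2,3-dimethoxyphenyl)prop-2-en-1-ol | COc1cccc(C(=C)CO)c1OC | intermediate
4 | methyl 2-hydroxy-4,6-dimethoxybenzoate | COC(=O)c1c(O)cc(OC)cc1OC | starting material
5 | methyl 2-{[2-(2,3-dimethoxyphenyl)prop-2-en-1-yl]oxy}-4,6-dimethoxybenzoate | COC(=O)c1c(OCC(=C)c2cccc(OC)c2OC)cc(OC)cc1OC | intermediate
6 | 2-{[2-(2,3-dimethoxyphenyl)prop-2-en-1-yl]oxy}-4,6-dimethoxybenzoic acid | OC(=O)c1c(OCC(=C)c2cccc(OC)c2OC)cc(OC)cc1OC | intermediate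
7 | 2-{[2-(2,3-dimethoxyphenyl)prop-2-en-1-yl]oxy}-4,6-dimethoxybenzoyl chloride (not isolated) | ClC(=O)c1c(OCC(=C)c2cccc(OC)c2OC)cc(OC)cc1OC | intermediate
8 | {[3-(2,3-dimethoxyphenyl)-5,7-dimethoxy-4-oxochroman-3-yl]methyl}palladium(II) chloride, ancillary ligand omitted, C3 arranged as in 10 (not isolated) | COc1cc(OC)c2c(c1)OC[C@@](c1cccc(OC)c1OC)(C[Pd]Cl)C2=O | intermediate
9 | five-membered palladacycle in which Pd bridges the C3–CH2 carbon and the ortho carbon of the dimethoxyphenyl ring, ancillary ligand omitted, C3 arranged as in 10 (not isolated) | COc1cc(OC)c2c(c1)OC[C@@]1(C[Pd]c3ccc(OC)c(OC)c31)C2=O | intermediate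
10 | (S)-4,5,5',7'-tetramethoxyspiro[bicyclo[4.2.0]octa-1,3,5-triene-7,3'-chroman]-4'-one: 5,7-dimethoxychroman-4-one spiro-fused at C3 to a benzocyclobutene whose aryl carbon on the spiro centre is ortho to OMe | COc1cc(OC)c2c(c1)OC[C@@]1(Cc3ccc(OC)c(OC)c31)C2=O | target

## Step count and risks

Total steps: 4. Longest linear sequence: 4 (1 or 2 → 3 → 5 → 6 → 10).

**Step 4 (highest risk).** The cascade is untested. Likely failures are decarbonylation of the aroyl–Pd before insertion, 7-endo insertion, slow four-membered reductive elimination (leading to protodepalladation or capture of the palladacycle by a second acid chloride, which slow addition is meant to suppress), and low ee. The ee must be measured by chiral HPLC, and the temperature kept at or below 110 °C so the benzocyclobutene does not open and racemise.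

The fallback closes the two rings in separate, well-precedented operations; it sets out from 2 and returns at 10. 4-Chloro-1,2-dimethoxybenzene is deprotonated between Cl and OMe (LiTMP, THF, −78 °C) to (6-chloro-2,3-dimethoxyphenyl)lithium F1. Quenching with i-PrOBpin, then aqueous NH4Cl, gives 2-(6-chloro-2,3-dimethoxyphenyl)-4,4,5,5-tetramethyl-1,3,2-dioxaborolane F2. Suzuki coupling of F2 with 2 (Pd(dppf)Cl2, K3PO4, dioxane/H2O, 80 °C; the vinyl bromide reacts and the hindered aryl chloride stays) gives 2-(6-chloro-2,3-dimethoxyphenyl)prop-2-en-1-ol F3. Mitsunobu etherification with commercial 2-hydroxy-4,6-dimethoxybenzaldehyde gives 2-{[2-(6-chloro-2,3-dimethoxyphenyl)prop-2-en-1-yl]oxy}-4,6-dimethoxybenzaldehyde F4. A chiral triazolium NHC-catalysed intramolecular alkene hydroacylation (DBU, dioxane, 80 °C; catalyst enantiomer chosen for S) closes the pyranone and sets C3, giving (S)-3-(6-chloro-2,3-dimethoxyphenyl)-5,7-dimethoxy-3-methylchroman-4-one F5. Pd(OAc)2/P(t-Bu)3·HBF4, K2CO3, DMF, 140 °C then closes the cyclobutene by methyl C(sp3)–H arylation to 10 without touching the quaternary centre.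

**Step 3.** The ester is flanked by two ortho alkoxy groups, so hydrolysis may be slow, and the 2,4,6-trioxygenated acid can decarboxylate on acidification. The fallback avoids the ester; it sets out from 3 and returns at 6. Mitsunobu etherification of 3 with 2-hydroxy-4,6-dimethoxybenzaldehyde gives 2-{[2-(2,3-dimethoxyphenyl)prop-2-en-1-yl]oxy}-4,6-dimethoxybenzaldehyde F6. Pinnick oxidation (NaClO2, NaH2PO4, excess 2-methyl-2-butene, t-BuOH/H2O, 0 °C to rt) then delivers 6 under buffered conditions.

**Step 2.** The phenol is hydrogen-bonded to the ester and hindered, so the Mitsunobu reaction may stall. The fallback reverses the order of bond formation; it sets out from 4 and returns at 5. O-Alkylation of 4 with 2,3-dibromoprop-1-ene (K2CO3, DMF, 50 °C) gives methyl 2-[(2-bromoprop-2-en-1-yl)oxy]-4,6-dimethoxybenzoate F7. Suzuki coupling of F7 with 1 (Pd(PPh3)4, K2CO3, DME/H2O, 80 °C) gives 5.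

## Further compounds

F1 | step 4 | (6-chloro-2,3-dimethoxyphenyl)lithium | [Li]c1c(Cl)ccc(OC)c1OC
F2 | step 4 | 2-(6-chloro-2,3-dimethoxyphenyl)-4,4,5,5-tetramethyl-1,3,2-dioxaborolane | COc1ccc(Cl)c(B2OC(C)(C)C(C)(C)O2)c1OC
F3 | step 4 | 2-(6-chloro-2,3-dimethoxyphenyl)prop-2-en-1-ol | COc1ccc(Cl)c(C(=C)CO)c1OC
F4 | step 4 | 2-{[2-(6-chloro-2,3-dimethoxyphenyl)prop-2-en-1-yl]oxy}-4,6-dimethoxybenzaldehyde | O=Cc1c(OCC(=C)c2c(Cl)ccc(OC)c2OC)cc(OC)cc1OC
F5 | step 4 | (S)-3-(6-chloro-2,3-dimethoxyphenyl)-5,7-dimethoxy-3-methylchroman-4-one | COc1cc(OC)c2c(c1)OC[C@@](c1c(Cl)ccc(OC)c1OC)(C)C2=O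
F6 | step 3 | 2-{[2-(2,3-dimethoxyphenyl)prop-2-en-1-yl]oxy}-4,6-dimethoxybenzaldehyde | O=Cc1c(OCC(=C)c2cccc(OC)c2OC)cc(OC)cc1OC
F7 | step 2 | methyl 2-[(2-bromoprop-2-en-1-yl)oxy]-4,6-dimethoxybenzoate | COC(=O)c1c(OCC(Br)=C)cc(OC)cc1OC
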